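**Retrosynthetic overview**

- Numbering runs from the carboxyl carbon (C1). The strategy rests on the C8–C9 ethylene that separates the tertiary carbinol C10 from the (E)-C6=C7 trisubstituted alkene: it is read as a hydroborated vinyl group on C10, so the C7–C8 bond is cut (sp3–sp2 coupling), after removal of three silyl ethers and a methyl ester.
- Head (C8–C12 plus arene): the styrenyl C11=C12 alkene comes from a Horner–Wadsworth–Emmons reaction of an α-silyloxy aldehyde with a benzylic phosphonate; C10 (S) comes from a palladium-catalysed dynamic kinetic asymmetric opening of racemic isoprene monoepoxide.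
- Tail (C1–C7): the C2=C3 enoate comes from a stabilised Wittig reaction of (E)-5-iodo-4-methylpent-4-enal, itself made by carboalumination–iodination of pent-4-yn-1-ol.
- No ring is formed anywhere in the route; the only ring, the hydroquinone arene, is bought as 2,5-dimethylhydroquinone.

Key step: step 12

Assumption: the (R,R)-configured bis(diphenylphosphinobenzamide) ligand is taken to deliver the (S)-diol 3; should the sense of induction prove opposite, the (S,S)-ligand is used with no other change.

**Route**

Step 1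
Reactants: 1 racemic 2-methyl-2-vinyloxirane
Product: 3 (S)-2-methylbut-3-ene-1,2-diol, via carbonate half-ester 2 (not isolated)
Conditions: Pd2(dba)3·CHCl3 (1 mol %), N,N'-[(1R,2R)-cyclohexane-1,2-diyl]bis[2-(diphenylphosphanyl)benzamide] (3 mol %), BEt3 (1 mol %), NaHCO3 (1.2 equiv), CH2Cl2/H2O, rt
Reagents that add atoms: sodium hydrogencarbonate, [Na+].OC([O-])=O
Why: Tsuji–Trost-type dynamic kinetic asymmetric transformation in which zerovalent palladium opens both epoxide enantiomers to π-allyl complexes that interconvert through the unsubstituted terminus, and boron-templated delivery of hydrogencarbonate to the tertiary terminus inside the chiral ligand pocket sets C10 as (S), the half-ester 2 then losing CO2.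

Step 2
Reactants: 3 (S)-2-methylbut-3-ene-1,2-diol
Product: 4 (S)-2-methyl-1,2-bis(triethylsilyloxy)but-3-ene
Conditions: TESOTf (2.5 equiv), 2,6-lutidine (3.5 equiv), CH2Cl2, −78 → 0 °C
Reagents that add atoms: triethylsilyl trifluoromethanesulfonate, CC[Si](CC)(CC)OS(=O)(=O)C(F)(F)F
Why: Silyl ether formation with a silyl triflate and a hindered pyridine base covers both the primary and the hindered tertiary allylic hydroxyl without touching the stereocentre.

Step 3
Reactants: 4 (S)-2-methyl-1,2-bis(triethylsilyloxy)but-3-ene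
Product: 5 (S)-2-methyl-2-(triethylsilyloxy)but-3-enal
Conditions: (COCl)2 (4 equiv), DMSO (8 equiv), CH2Cl2, −78 → −30 °C; then Et3N, −78 → 0 °C
Reagents that add atoms: none
Why: Swern oxidation applied directly to a primary triethylsilyl ether, in which the activated sulfoxide cleaves the accessible primary O–Si bond and oxidises that carbon while the tertiary silyl ether is too hindered to react, and the fully substituted α-carbon cannot epimerise.

Step 4
Reactants: 6 2,5-dimethylhydroquinone
Product: 7 2,5-dimethyl-1,4-bis(triisopropylsilyloxy)benzene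
Conditions: TIPSCl (2.4 equiv), imidazole (5 equiv), DMF, rt → 40 °C
Reagents that add atoms: chlorotriisopropylsilane, CC(C)[Si](Cl)(C(C)C)C(C)C
Why: Imidazole-promoted silylation of both phenols gives bulky aryl silyl ethers that tolerate the later radical, basic and cross-coupling conditions.

Step 5
Reactants: 7 2,5-dimethyl-1,4-bis(triisopropylsilyloxy)benzene
Product: 8 1-(bromomethyl)-4-methyl-2,5-bis(triisopropylsilyloxy)benzene
Conditions: NBS (0.9 equiv), AIBN (5 mol %), PhCF3, 80 °C
Reagents that add atoms: N-bromosuccinimide, O=C1CCC(=O)N1Br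
Why: Wohl–Ziegler radical benzylic bromination in a non-polar medium, where sub-stoichiometric NBS limits double bromination of the two equivalent methyl groups and unreacted 7 is recycled.

Step 6
Reactants: 8 1-(bromomethyl)-4-methyl-2,5-bis(triisopropylsilyloxy)benzene
Product: 9 diethyl [4-methyl-2,5-bis(triisopropylsilyloxy)benzyl]phosphonate
Conditions: P(OEt)3 (3 equiv, neat), 130 °C
Reagents that add atoms: triethyl phosphite, CCOP(OCC)OCC
Why: Michaelis–Arbuzov reaction of a benzylic bromide, and the polar phosphonate is easily separated from any carried-over 7 or bis-phosphonate.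

Step 7
Reactants: 5 (S)-2-methyl-2-(triethylsilyloxy)but-3-enal; 9 diethyl [4-methyl-2,5-bis(triisopropylsilyloxy)benzyl]phosphonate
Product: 10 triethyl{[(3S,1E)-3-methyl-1-[4-methyl-2,5-bis(triisopropylsilyloxy)phenyl]penta-1,4-dien-3-yl]oxy}silane
Conditions: 9 (1.2 equiv), NaN(SiMe3)2, THF, −78 °C; then 5, −78 °C → rt
Reagents that add atoms: none
Why: Horner–Wadsworth–Emmons olefination of a non-enolisable aldehyde with a benzylic phosphonate anion should give the (E)-styrene through the less congested elimination pathway, the bulk of the triisopropylsilyl groups suppressing silyl transfer to the benzylic carbanion.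

Step 8
Reactants: 11 pent-4-yn-1-ol
Product: 13 (E)-5-iodo-4-methylpent-4-en-1-ol, via alkenylalane 12 (not isolated)
Conditions: AlMe3 (3 equiv), Cp2ZrCl2 (25 mol %), CH2Cl2, 0 °C → rt; then I2, THF, −30 → 0 °C
Reagents that add atoms: trimethylaluminium, C[Al](C)C; iodine, II
Why: Negishi zirconium-catalysed carboalumination adds methyl and aluminium syn across the terminal alkyne with aluminium at the terminus, and iodinolysis of the C–Al bond with retention fixes the (E)-geometry of the future C6=C7 alkene.

Step 9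
Reactants: 13 (E)-5-iodo-4-methylpent-4-en-1-ol
Product: 14 (E)-5-iodo-4-methylpent-4-enal
Conditions: TEMPO (10 mol %), PhI(OAc)2 (1.1 equiv), CH2Cl2, rt
Reagents that add atoms: none
Why: Oxoammonium-mediated oxidation of a primary alcohol stops at the aldehyde and leaves the alkenyl iodide untouched.

Step 10
Reactants: 15 methyl (triphenylphosphoranylidene)acetate; 16 5-bromo-2-methylpent-2-ene
Product: 18 methyl 6-methyl-2-(triphenylphosphoranylidene)hept-5-enoate, via phosphonium bromide 17 (not isolated)
Conditions: 16 (1.5 equiv), NaI (10 mol %), MeCN, 80 °C; then 2 M aq. NaOH, CH2Cl2, 0 °C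
Reagents that add atoms: none
Why: C-alkylation of an ester-stabilised phosphonium ylide by a primary halide (iodide-assisted) gives the α-substituted phosphonium salt, which hydroxide deprotonates to the new stabilised ylide.

Step 11
Reactants: 14 (E)-5-iodo-4-methylpent-4-enal; 18 methyl 6-methyl-2-(triphenylphosphoranylidene)hept-5-enoate
Product: 19 methyl (2E,6E)-7-iodo-6-methyl-2-(4-methylpent-3-en-1-yl)hepta-2,6-dienoate
Conditions: 18 (1.3 equiv), toluene, 80 °C
Reagents that add atoms: none
Why: Wittig reaction of a stabilised α-substituted ylide with an unhindered aliphatic aldehyde should place the ester trans to the aldehyde chain, giving the (2E)-enoate.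

Step 12
Reactants: 10 triethyl{[(3S,1E)-3-methyl-1-[4-methyl-2,5-bis(triisopropylsilyloxy)phenyl]penta-1,4-dien-3-yl]oxy}silane; 19 methyl (2E,6E)-7-iodo-6-methyl-2-(4-methylpent-3-en-1-yl)hepta-2,6-dienoate
Product: 21 methyl (2E,6E,10S,11E)-6,10-dimethyl-2-(4-methylpent-3-en-1-yl)-12-[4-methyl-2,5-bis(triisopropylsilyloxy)phenyl]-10-(triethylsilyloxy)dodeca-2,6,11-trienoate, via B-alkyl-9-BBN 20 (not isolated)
Conditions: 10 (1.3 equiv), 9-BBN (1.5 equiv), THF, 0 °C → rt; then 3 M aq. K3PO4; then 19, Pd(dppf)Cl2·CH2Cl2 (5 mol %), AsPh3 (10 mol %), DMF, rt, degassed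
Reagents that add atoms: none
Why: 9-BBN adds its B–H bond anti-Markovnikov across the monosubstituted C8=C9 vinyl group of 10 through a four-centre transition state, giving the primary alkylborane 20. Zerovalent palladium, formed from Pd(dppf)Cl2, inserts into the C7–I bond of 19 with retention of geometry, the base-activated borate transfers its primary alkyl group to the alkenylpalladium iodide, and reductive elimination forms the C7–C8 bond; the closest known reaction type is the 9-BBN hydroboration/B-alkyl Suzuki–Miyaura coupling with alkenyl iodides used to join polyene fragments. No ring is closed and no stereocentre is created: C10 (S) is remote from the reacting atoms, and the C2=C3, C6=C7 and C11=C12 geometries are carried through unchanged. The step needs chemoselective hydroboration of the terminal vinyl group over the 1,2-disubstituted styrenyl alkene, which the bulk of 9-BBN and the fully substituted C10 next to that alkene secure, and the trisubstituted alkenes of 19 never meet free B–H because residual borane is quenched by the aqueous base before 19 is added. The wide bite angle of dppf favours reductive elimination over β-hydride elimination, and phosphate at room temperature should spare the methyl ester and the aryl silyl ethers.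

Step 13
Reactants: 21 fully protected coupling product
Product: 22 methyl (2E,6E,10S,11E)-12-(2,5-dihydroxy-4-methylphenyl)-10-hydroxy-6,10-dimethyl-2-(4-methylpent-3-en-1-yl)dodeca-2,6,11-trienoate
Conditions: Bu4NF (5 equiv), AcOH (5 equiv), degassed THF, 0 °C → rt, argon
Reagents that add atoms: none
Why: Fluoride-mediated desilylation removes the two aryl silyl ethers and the tertiary triethylsilyl ether, the acetic acid buffer keeping the hydroquinone protonated and so less prone to air oxidation, without any acid that could ionise the styrenyl carbinol.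

Step 14
Reactants: 22 methyl ester triol
Product: 23 (2E,6E,10S,11E)-12-(2,5-dihydroxy-4-methylphenyl)-10-hydroxy-6,10-dimethyl-2-(4-methylpent-3-en-1-yl)dodeca-2,6,11-trienoic acid (CNP0134639.1)
Conditions: LiOH·H2O (10 equiv), degassed THF/MeOH/H2O (3:1:1), rt → 40 °C, argon, dark; then cold pH 4 phosphate buffer (H3PO4/NaH2PO4)
Reagents that add atoms: lithium hydroxide, [Li+].[OH-]
Why: Saponification by acyl–oxygen cleavage of the conjugated methyl ester under strictly oxygen-free conditions, followed by only mildly acidic cold work-up, should free the acid without oxidising the hydroquinone or cyclising the ortho-hydroxystyryl carbinol.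

**Compound list**

1 | racemic 2-methyl-2-vinyloxirane (isoprene monoepoxide) | CC1(C=C)CO1 | starting material
2 | (S)-1-hydroxy-2-methylbut-3-en-2-yl hydrogen carbonate (formed in situ) | C=C[C@](C)(OC(=O)O)CO | intermediate
3 | (S)-2-methylbut-3-ene-1,2-diol | C=C[C@](C)(O)CO | intermediate
4 | (S)-2-methyl-1,2-bis(triethylsilyloxy)but-3-ene | C=C[C@](C)(O[Si](CC)(CC)CC)CO[Si](CC)(CC)CC | intermediate
5 | (S)-2-methyl-2-(triethylsilyloxy)but-3-enal | C=C[C@](C)(O[Si](CC)(CC)CC)C=O | intermediate
6 | 2,5-dimethylhydroquinone | Cc1cc(O)c(C)cc1O | starting material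
7 | 2,5-dimethyl-1,4-bis(triisopropylsilyloxy)benzene | Cc1cc(O[Si](C(C)C)(C(C)C)C(C)C)c(C)cc1O[Si](C(C)C)(C(C)C)C(C)C | intermediate
8 | 1-(bromomethyl)-4-methyl-2,5-bis(triisopropylsilyloxy)benzene | BrCc1cc(O[Si](C(C)C)(C(C)C)C(C)C)c(C)cc1O[Si](C(C)C)(C(C)C)C(C)C | intermediate
9 | diethyl [4-methyl-2,5-bis(triisopropylsilyloxy)benzyl]phosphonate | CCOP(=O)(OCC)Cc1cc(O[Si](C(C)C)(C(C)C)C(C)C)c(C)cc1O[Si](C(C)C)(C(C)C)C(C)C | intermediate
10 | triethyl{[(3S,1E)-3-methyl-1-[4-methyl-2,5-bis(triisopropylsilyloxy)phenyl]penta-1,4-dien-3-yl]oxy}silane (head) | C=C[C@](C)(O[Si](CC)(CC)CC)/C=C/c1cc(O[Si](C(C)C)(C(C)C)C(C)C)c(C)cc1O[Si](C(C)C)(C(C)C)C(C)C | intermediate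
11 | pent-4-yn-1-ol | C#CCCCO | starting material
12 | dimethyl[(E)-5-(dimethylaluminiooxy)-2-methylpent-1-en-1-yl]alane (formed in situ) | C[Al](C)/C=C(\C)CCCO[Al](C)C | intermediate
13 | (E)-5-iodo-4-methylpent-4-en-1-ol | OCCC/C(C)=C/I | intermediate
14 | (E)-5-iodo-4-methylpent-4-enal | O=CCC/C(C)=C/I | intermediate
15 | methyl (triphenylphosphoranylidene)acetate | COC(=O)C=P(c1ccccc1)(c1ccccc1)c1ccccc1 | starting material
16 | 5-bromo-2-methylpent-2-ene | CC(C)=CCCBr | starting material
17 | (1-methoxy-6-methyl-1-oxohept-5-en-2-yl)triphenylphosphonium bromide (formed in situ) | COC(=O)C(CCC=C(C)C)[P+](c1ccccc1)(c1ccccc1)c1ccccc1.[Br-] | intermediate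
18 | methyl 6-methyl-2-(triphenylphosphoranylidene)hept-5-enoate | COC(=O)C(CCC=C(C)C)=P(c1ccccc1)(c1ccccc1)c1ccccc1 | intermediate
19 | methyl (2E,6E)-7-iodo-6-methyl-2-(4-methylpent-3-en-1-yl)hepta-2,6-dienoate (tail) | I/C=C(\C)CC/C=C(\CCC=C(C)C)C(=O)OC | intermediate
20 | 9-[(3S,4E)-3-methyl-5-[4-methyl-2,5-bis(triisopropylsilyloxy)phenyl]-3-(triethylsilyloxy)pent-4-en-1-yl]-9-borabicyclo[3.3.1]nonane (formed in situ) | C1CCC2CCCC1B2CC[C@](C)(O[Si](CC)(CC)CC)/C=C/c1cc(O[Si](C(C)C)(C(C)C)C(C)C)c(C)cc1O[Si](C(C)C)(C(C)C)C(C)C | intermediate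
21 | methyl (2E,6E,10S,11E)-6,10-dimethyl-2-(4-methylpent-3-en-1-yl)-12-[4-methyl-2,5-bis(triisopropylsilyloxy)phenyl]-10-(triethylsilyloxy)dodeca-2,6,11-trienoate | CC(C)=CCC/C(=C\CC/C(C)=C/CC[C@](C)(O[Si](CC)(CC)CC)/C=C/c1cc(O[Si](C(C)C)(C(C)C)C(C)C)c(C)cc1O[Si](C(C)C)(C(C)C)C(C)C)C(=O)OC | intermediate
22 | methyl (2E,6E,10S,11E)-12-(2,5-dihydroxy-4-methylphenyl)-10-hydroxy-6,10-dimethyl-2-(4-methylpent-3-en-1-yl)dodeca-2,6,11-trienoate | CC(C)=CCC/C(=C\CC/C(C)=C/CC[C@](C)(O)/C=C/c1cc(O)c(C)cc1O)C(=O)OC | intermediate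
23 | (2E,6E,10S,11E)-12-(2,5-dihydroxy-4-methylphenyl)-10-hydroxy-6,10-dimethyl-2-(4-methylpent-3-en-1-yl)dodeca-2,6,11-trienoic acid | CC(C)=CCC/C(=C\CC/C(C)=C/CC[C@](C)(O)/C=C/c1cc(O)c(C)cc1O)C(=O)O | target

**Step count**

Total: 14 steps. Longest linear sequence: 7 steps (1, 2, 3, 7, 12, 13, 14; the arene branch 4, 5, 6, 7, 12, 13, 14 is equally long).

**Steps most likely to fail, with fallbacks**

Step 12. The coupling may stall through slow transfer of the alkyl group from boron to palladium, with protodeboronation or β-hydride elimination taking over, and the aqueous base may strip the aryl silyl ethers. The fallback sets out from 10 and returns at 21, replacing the boron coupling by a base-free organozinc coupling. Compound 10 is hydroborated as before to 20 and oxidised in the same flask with NaBO3·4H2O to (3S,4E)-3-methyl-5-[4-methyl-2,5-bis(triisopropylsilyloxy)phenyl]-3-(triethylsilyloxy)pent-4-en-1-ol F1. Iodine, PPh3 and imidazole in CH2Cl2 convert it into the primary iodide triethyl{[(3S,1E)-5-iodo-3-methyl-1-[4-methyl-2,5-bis(triisopropylsilyloxy)phenyl]pent-1-en-3-yl]oxy}silane F2. Zinc dust with LiCl in THF inserts into the C–I bond to give the alkylzinc iodide F3, which is joined to 19 by Negishi coupling (Pd(PPh3)4, THF/DMA, rt → 40 °C) to give 21.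

Step 7. The hindered aldehyde may add slowly to the electron-rich benzylic phosphonate anion, the adduct may eliminate sluggishly, and the triethylsilyl group may migrate to the newly formed alkoxide. The fallback sets out from 8 (with 5) and returns at 10, using a sulfone-based olefination that eliminates through a Smiles rearrangement instead of an oxaphosphetane. Bromide 8 is treated with 1-phenyl-1H-tetrazole-5-thiol and K2CO3 in acetone to give the sulfide 5-{[4-methyl-2,5-bis(triisopropylsilyloxy)benzyl]sulfanyl}-1-phenyl-1H-tetrazole F4. Oxidation with (NH4)6Mo7O24·4H2O and H2O2 in EtOH gives the sulfone 5-{[4-methyl-2,5-bis(triisopropylsilyloxy)benzyl]sulfonyl}-1-phenyl-1H-tetrazole F5. Deprotonation of F5 with KN(SiMe3)2 in DME at −60 °C and addition of aldehyde 5 (Julia–Kocienski olefination) should give the (E)-styrene 10.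

Step 14. The free hydroquinone may be oxidised to the quinone in the alkaline medium, the α-branched conjugated ester may hydrolyse slowly, and acidification may cyclise the ortho-hydroxystyryl carbinol to a 2H-chromene. The fallback sets out from 19 and returns at 23, moving the hydrolysis ahead of the coupling so that the last step is a single fluoride treatment. Ester 19 is saponified (LiOH, THF/MeOH/H2O) to (2E,6E)-7-iodo-6-methyl-2-(4-methylpent-3-en-1-yl)hepta-2,6-dienoic acid F6. The acid is re-esterified with 2-(trimethylsilyl)ethanol, EDC·HCl and DMAP in CH2Cl2 to the 2-(trimethylsilyl)ethyl ester F7. F7 is coupled with borane 20 (from 10) under the conditions of step 12 to give the tris-silyl 2-(trimethylsilyl)ethyl ester F8. Excess Bu4NF in degassed THF then removes the three silyl ethers and the ester group together, and cold pH 4 phosphate buffer work-up gives 23.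

**Further compounds**

F1 | step 12 | (3S,4E)-3-methyl-5-[4-methyl-2,5-bis(triisopropylsilyloxy)phenyl]-3-(triethylsilyloxy)pent-4-en-1-ol | OCC[C@](C)(O[Si](CC)(CC)CC)/C=C/c1cc(O[Si](C(C)C)(C(C)C)C(C)C)c(C)cc1O[Si](C(C)C)(C(C)C)C(C)C
F2 | step 12 | triethyl{[(3S,1E)-5-iodo-3-methyl-1-[4-methyl-2,5-bis(triisopropylsilyloxy)phenyl]pent-1-en-3-yl]oxy}silane | ICC[C@](C)(O[Si](CC)(CC)CC)/C=C/c1cc(O[Si](C(C)C)(C(C)C)C(C)C)c(C)cc1O[Si](C(C)C)(C(C)C)C(C)C
F3 | step 12 | [(3S,4E)-3-methyl-5-[4-methyl-2,5-bis(triisopropylsilyloxy)phenyl]-3-(triethylsilyloxy)pent-4-en-1-yl]zinc iodide | I[Zn]CC[C@](C)(O[Si](CC)(CC)CC)/C=C/c1cc(O[Si](C(C)C)(C(C)C)C(C)C)c(C)cc1O[Si](C(C)C)(C(C)C)C(C)C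
F4 | step 7 | 5-{[4-methyl-2,5-bis(triisopropylsilyloxy)benzyl]sulfanyl}-1-phenyl-1H-tetrazole | Cc1cc(O[Si](C(C)C)(C(C)C)C(C)C)c(CSc2nnnn2-c2ccccc2)cc1O[Si](C(C)C)(C(C)C)C(C)C
F5 | step 7 | 5-{[4-methyl-2,5-bis(triisopropylsilyloxy)benzyl]sulfonyl}-1-phenyl-1H-tetrazole | Cc1cc(O[Si](C(C)C)(C(C)C)C(C)C)c(CS(=O)(=O)c2nnnn2-c2ccccc2)cc1O[Si](C(C)C)(C(C)C)C(C)C
F6 | step 14 | (2E,6E)-7-iodo-6-methyl-2-(4-methylpent-3-en-1-yl)hepta-2,6-dienoic acid | I/C=C(\C)CC/C=C(\CCC=C(C)C)C(=O)O
F7 | step 14 | 2-(trimethylsilyl)ethyl (2E,6E)-7-iodo-6-methyl-2-(4-methylpent-3-en-1-yl)hepta-2,6-dienoate | I/C=C(\C)CC/C=C(\CCC=C(C)C)C(=O)OCC[Si](C)(C)C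
F8 | step 14 | 2-(trimethylsilyl)ethyl (2E,6E,10S,11E)-6,10-dimethyl-2-(4-methylpent-3-en-1-yl)-12-[4-methyl-2,5-bis(triisopropylsilyloxy)phenyl]-10-(triethylsilyloxy)dodeca-2,6,11-trienoate | CC(C)=CCC/C(=C\CC/C(C)=C/CC[C@](C)(O[Si](CC)(CC)CC)/C=C/c1cc(O[Si](C(C)C)(C(C)C)C(C)C)c(C)cc1O[Si](C(C)C)(C(C)C)C(C)C)C(=O)OCC[Si](C)(C)C
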